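The data were computed with constants of no real substance.

A plateau printed in per cent tempts one to treat it as the yield of the recipe and carry it to another charge, but a plateau can also be a fixed count of turnovers.

all flasks: reagent 0.143 M; free catalyst 55 µM; added ligand 58 µM

| flask | starting material | capture agent | remark | time |
|---|---|---|---|---|
| Saturday's | 0.11 M | 0.011 M | run made earlier |  |
| Thursday's | 0.055 M | 0.011 M | run made earlier |  |
| Monday's | 0.22 M | 0.011 M | run made earlier |  |
| alder | 0.11 M | 0.0110 M | a single well-mixed tank run continuously and read at steady state, 8.0 h in it on average |  |
| larch | 0.11 M (fed, over 6.40 h) | 0.0110 M | a stirred flask in which starting material is dosed at a steady rate over 6.40 h without added volume, worked up at 8.0 h | 8.0 h |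
| ash | 0.11 M | 0.0110 M | plug flow through a tube for 8.0 h, no back-mixing | 8.0 h |
| elm | 0.11 M | 0.0110 M | a closed flask charged with all of it at once and left for 8.0 h | 8.0 h |

| run | time / h | product / % | starting material / % |
|---|---|---|---|
| Saturday's | 0.667 | 12.6 | 88.2 |
| Saturday's | 1.33 | 13.4 | 85.1 |
| Saturday's | 2.50 | 13.2 | 85.7 |
| Saturday's | 4.00 | 15.3 | 87.2 |
| Saturday's | 8.00 | 11.2 | 86.7 |
| Thursday's | 1.00 | 25.6 | 73.4 |
| Thursday's | 2.00 | 27.0 | 73.2 |
| Thursday's | 3.00 | 28.3 | 73.5 |
| Thursday's | 4.00 | 27.5 | 73.0 |
| Thursday's | 5.00 | 26.6 | 72.7 |
| Monday's | 0.417 | 5.8 | 94.3 |
| Monday's | 1.33 | 5.5 | 89.9 |
| Monday's | 2.00 | 6.6 | 93.0 |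
| Monday's | 3.00 | 7.2 | 93.9 |
| Monday's | 5.00 | 6.6 | 93.3 |

(each reading ± 1 percentage point)

- the stated concentrations are those of everything mixed, before any reaction; amounts are the same in each set-up
- the feed brings no volume worth counting
- the earlier runs were made in a closed, stirred flask

* the set-up with the highest amount of product at the outlet or at the end, in percent of the starting material put in ("none" if the first two lie within 2 percentage points) (alder / larch / ash / elm / none)
* amount of product at the outlet or at the end, in percent of the starting material put in, alder
* amount of product at the outlet or at the end, in percent of the starting material put in, larch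
* amount of product at the outlet or at the end, in percent of the starting material put in, ash
* amount of product at the outlet or at the end, in percent of the starting material put in, elm

Thursday's product moves from 25.6% at 1.00 h to 26.6% at 5.00 h, a change of 1 percentage point against a scatter of 1 point, with 72.7% of the starting material still present. Averaged over their readings, the plateau fraction is 27.0% on Thursday's and 6.34% on Monday's. In logarithms, the charge rises by 0.602 decades between these runs and the fraction falls by 0.629, so the fraction moves while fraction times charge stands nearly still.

The quantity to carry is therefore the turnover ceiling, a turnover number: the plateau fraction times the charge of starting material, over the charge of free catalyst, 270 from Thursday's product. Free catalyst, reagent and capture agent were each charged alike in Saturday's, Thursday's and Monday's runs, so these runs cannot say which of them, if any, caps the product.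

A second way uses the fraction of starting material lost, a different column, and Thursday's gives 268. On Monday's the two ways part, at 254 from product and 285 from loss. The cheat is Monday's reading of 89.9% at 1.33 h, whose balance with product comes to 95.4%; without that reading, the loss gives 255.

The asked flasks hold the same charges as Saturday's, so this reckoning gives 13.5% in each. In alder, 8.00% of what leaves the tank is younger than 0.667 h, the first reading of Saturday's run at the same charges, which by this reckoning puts 1.1 points at stake, less than the margin.

The forecast gives 13%, 13%, 13% and 13% for alder, larch, ash and elm, with none as best, on the ground that “Each volume of charge carries the same limiting capacity”.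

The flasks give 13.1%, 13.5%, 13.5% and 13.5%, in the same order, with none as best.

    free catalyst + added ligand ⇌ idle complex, settled at all times (K = 35000 M⁻¹)
    capture agent + catalyst intermediate C → trapped intermediate (k = 440 M⁻¹ min⁻¹)
    catalyst intermediate B → by-product + catalyst intermediate C (k = 120 min⁻¹)
    starting material + catalyst intermediate A ⇌ catalyst intermediate B (K = 12.0 M⁻¹, k = 940 M⁻¹ min⁻¹)
    reagent + free catalyst → catalyst intermediate A (k = 770 M⁻¹ min⁻¹)
    catalyst intermediate C → free catalyst + product (k = 1300 min⁻¹)

In ash, the step from catalyst intermediate B to by-product + catalyst intermediate C had 96% of its turnover behind it by 0.800 h. At 8.00 h in ash, the catalyst stood 100% as trapped intermediate and 0% as free catalyst, beside 86% of the starting material and 99.5% of the capture agent. Ash's product amounts to 269 turnovers. For ash with 1.4 × 10⁻⁴ M of free catalyst, the ceiling gives 34.4%, and that flask gives 34.4%. Ash's product has moved by 5 points at 0.00803 M of capture agent, or at 75.4 µM of free catalyst, each moved with the other charges and the time held.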